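## Retrosynthetic overview

1. Target ⇐ desilylation, C6 aroylation, Luche reduction, C3 acetylation and convex-face dihydroxylation of the cis-fused hydroazulene dienone 15 (as its TBS ether 16).
2. Seven-membered ring (formed last) ⇐ ring-closing metathesis (C7=C8) of acryloyl ketone / methallyl carbinol 14; the C10 carbinol ⇐ chiral phosphoric acid methallylboration of aldehyde 11.
3. 11 ⇐ vinyl-metal opening (C6) and oxidation (C10) of the cis-fused cyclopentene lactone 7; the lactone is a temporary ring that locks C6 and C10 cis.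
4. Cyclopentene (second ring) ⇐ intramolecular McMurry coupling (C3=C4) of keto-aldehyde 6.
5. C1 quaternary stereocentre ⇐ aminocatalytic conjugate addition of acetaldehyde to the achiral acyl butenolide 4 (first ring, from hydroxyacetone and ethyl isobutyrylacetate).

Assumptions: locants C1–C10 follow daucane numbering (C1 = ring-fusion C–CH3, C2 = CH2, C3 = C–OAc, C4 = C(OH)iPr, C5 = ring-fusion CH, C6 = C–O-aroyl, C7=C8(CH3), C9 = CH2, C10 = CHOH; β = face of the C1 methyl), so the target is the cis-fused 1β-Me, 5β-H, 3β-OAc, 4β-OH, 6α-O-aroyl, 10β-OH compound; acid 20 is taken as purchasable; the TRIP antipode named is that predicted by the accepted model to give the drawn configuration, and each of the other chiral catalysts is used as the enantiomer that delivers the drawn product.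

## Route

Step 1
Reactants: 1 hydroxyacetone; 2 ethyl 4-methyl-3-oxopentanoate
Product: 4 4-methyl-3-(2-methylpropanoyl)furan-2(5H)-one, via acetonyl ester 3 (not isolated)
Conditions: DMAP (10 mol%), toluene, reflux (−EtOH); then piperidine/AcOH (cat.), reflux, Dean–Stark
Reagents that add atoms: none
Why: Transesterification of the β-keto ester gives 3, whose active methylene condenses with the ketone (intramolecular Knoevenagel condensation) to the α-acyl butenolide; no stereocentre is formed.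

Step 2
Reactants: 4 4-methyl-3-(2-methylpropanoyl)furan-2(5H)-one; 5 acetaldehyde
Product: 6 2-[(3S)-3-methyl-4-(2-methylpropanoyl)-5-oxooxolan-3-yl]acetaldehyde (epimers/enol at the α-acyl carbon)
Conditions: α,α-diphenylprolinol TMS ether (20 mol%, enantiomer giving (3S)-6), 4-nitrophenol (20 mol%), MeCHO (5 equiv), 1,4-dioxane, 4 °C → rt; aq. work-up
Reagents that add atoms: none
Why: Proposed new method: the acetaldehyde enamine adds to the β-carbon of the doubly activated, s-cis-locked tetrasubstituted alkene of 4 (Michael addition, or inverse-demand oxa-[4+2] then hydrolysis), the CPh2(OTMS) group blocking one enamine face so that one face of the planar butenolide is attacked and the C1 quaternary centre is set (S); the closest known reactions are prolinol-ether-catalysed Michael additions of acetaldehyde to nitroalkenes and aminocatalytic additions of aldehydes to alkylidene malonates and β,γ-unsaturated α-keto esters, not yet shown for a tetrasubstituted cyclic alkylidene β-keto lactone forming an all-carbon quaternary centre.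

Step 3
Reactants: 6 2-[(3S)-3-methyl-4-(2-methylpropanoyl)-5-oxooxolan-3-yl]acetaldehyde
Product: 7 (3aS,6aR)-3a-methyl-6-(propan-2-yl)-3,3a,4,6a-tetrahydro-1H-cyclopenta[c]furan-1-one
Conditions: TiCl4, Zn, pyridine, THF, reflux, slow addition of 6
Reagents that add atoms: none
Why: Intramolecular McMurry coupling of the 1,5-keto-aldehyde gives the trisubstituted cyclopentene; only the epimer with the acyl group cis to the CH2CHO arm can close and the β-keto lactone epimerises under the conditions, so C5 is fixed by the cis-bicyclo[3.3.0] ring fusion.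

Step 4
Reactants: 7 (3aS,6aR)-3a-methyl-6-(propan-2-yl)-3,3a,4,6a-tetrahydro-1H-cyclopenta[c]furan-1-one; 8 vinylmagnesium bromide
Product: 10 1-[(1R,5S)-5-(hydroxymethyl)-5-methyl-2-(propan-2-yl)cyclopent-2-en-1-yl]prop-2-en-1-one, via lactol 9 (not isolated)
Conditions: CH2=CHMgBr (1.1 equiv), CeCl3 (1.2 equiv), THF, −78 °C; then aq. NH4Cl
Reagents that add atoms: none
Why: Organocerium mono-addition to the γ-lactone (nucleophilic acyl substitution) gives a tetrahedral alkoxide that is stable at −78 °C and opens on work-up to the γ-hydroxy vinyl ketone; CeCl3 suppresses enolisation at C5.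

Step 5
Reactants: 10 1-[(1R,5S)-5-(hydroxymethyl)-5-methyl-2-(propan-2-yl)cyclopent-2-en-1-yl]prop-2-en-1-one
Product: 11 (1S,2R)-1-methyl-2-(prop-2-enoyl)-3-(propan-2-yl)cyclopent-3-ene-1-carbaldehyde
Conditions: Dess–Martin periodinane, CH2Cl2, 0 °C → rt
Reagents that add atoms: none
Why: Dess–Martin oxidation of the neopentyl primary alcohol under near-neutral conditions gives an aldehyde with no α-hydrogen, so neither C1 nor the β,γ-unsaturated ketone is disturbed.

Step 6
Reactants: 11 (1S,2R)-1-methyl-2-(prop-2-enoyl)-3-(propan-2-yl)cyclopent-3-ene-1-carbaldehyde; 12 4,4,5,5-tetramethyl-2-(2-methylprop-2-en-1-yl)-1,3,2-dioxaborolane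
Product: 14 1-[(1R,5S)-5-[(1S)-1-hydroxy-3-methylbut-3-en-1-yl]-5-methyl-2-(propan-2-yl)cyclopent-2-en-1-yl]prop-2-en-1-one, via pinacol borate 13 (not isolated)
Conditions: (S)-TRIP phosphoric acid (5 mol%), 4 Å MS, toluene, −30 °C → rt; aq. NaHCO3
Reagents that add atoms: none
Why: Chiral phosphoric acid-catalysed allylboration proceeds through a chair six-membered transition state with the acid hydrogen-bonded to the boronate oxygen and the formyl hydrogen, so the catalyst delivers the methallyl group to the Si face and sets C10 (S); the ketone does not react.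

Step 7
Reactants: 14 1-[(1R,5S)-5-[(1S)-1-hydroxy-3-methylbut-3-en-1-yl]-5-methyl-2-(propan-2-yl)cyclopent-2-en-1-yl]prop-2-en-1-one
Product: 15 (3aR,8S,8aS)-8-hydroxy-6,8a-dimethyl-3-(propan-2-yl)-3a,7,8,8a-tetrahydroazulen-4(1H)-one
Conditions: Hoveyda–Grubbs II (5 mol%), toluene, 80 °C, Ar sparge
Reagents that add atoms: none
Why: Ring-closing metathesis between the acryloyl group and the 1,1-disubstituted methallyl alkene, held cis on the cyclopentene, closes the seven-membered enone with the trisubstituted C7=C8 bond; the ring trisubstituted alkene is inert.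

Step 8
Reactants: 15 (3aR,8S,8aS)-8-hydroxy-6,8a-dimethyl-3-(propan-2-yl)-3a,7,8,8a-tetrahydroazulen-4(1H)-one
Product: 16 (3aR,8S,8aS)-8-[(tert-butyldimethylsilyl)oxy]-6,8a-dimethyl-3-(propan-2-yl)-3a,7,8,8a-tetrahydroazulen-4(1H)-one
Conditions: TBSOTf, 2,6-lutidine, CH2Cl2, −78 °C
Reagents that add atoms: tert-butyldimethylsilyl trifluoromethanesulfonate, CC(C)(C)[Si](C)(C)OS(=O)(=O)C(F)(F)F
Why: Silylation of the hindered C10 alcohol (silyl ether formation) at −78 °C is faster than enol silylation of the ketone and keeps this hydroxyl out of the later acylations.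

Step 9
Reactants: 16 (3aR,8S,8aS)-8-[(tert-butyldimethylsilyl)oxy]-6,8a-dimethyl-3-(propan-2-yl)-3a,7,8,8a-tetrahydroazulen-4(1H)-one
Product: 17 10β-[(tert-butyldimethylsilyl)oxy]-3β,4β-dihydroxy-5β-H-dauc-7-en-6-one
Conditions: OsO4 (5 mol%), NMO, acetone/H2O 8:1, 0 °C → rt
Reagents that add atoms: N-methylmorpholine N-oxide, C[N+]1([O-])CCOCC1; water, O
Why: Upjohn dihydroxylation attacks the electron-rich cyclopentene in preference to the enone alkene and adds syn from the convex β face, anti to the C5 acyl arm, setting C3 and C4 (both OH β, isopropyl α).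

Step 10
Reactants: 17 10β-[(tert-butyldimethylsilyl)oxy]-3β,4β-dihydroxy-5β-H-dauc-7-en-6-one
Product: 18 3β-acetoxy-10β-[(tert-butyldimethylsilyl)oxy]-4β-hydroxy-5β-H-dauc-7-en-6-one
Conditions: Ac2O, pyridine, DMAP (cat.), CH2Cl2, 0 °C → rt
Reagents that add atoms: acetic anhydride, CC(=O)OC(C)=O
Why: DMAP-catalysed acylation takes the secondary C3 hydroxyl and leaves the tertiary C4 hydroxyl untouched.

Step 11
Reactants: 18 3β-acetoxy-10β-[(tert-butyldimethylsilyl)oxy]-4β-hydroxy-5β-H-dauc-7-en-6-one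
Product: 19 3β-acetoxy-10β-[(tert-butyldimethylsilyl)oxy]-5β-H-dauc-7-ene-4β,6α-diol
Conditions: NaBH4, CeCl3·7H2O, MeOH, −78 °C
Reagents that add atoms: none
Why: Luche 1,2-reduction of the enone delivers hydride from the convex β face (the side of H-5, away from the α isopropyl group) and gives the 6α allylic alcohol; the acetate survives.

Step 12
Reactants: 19 3β-acetoxy-10β-[(tert-butyldimethylsilyl)oxy]-5β-H-dauc-7-ene-4β,6α-diol; 20 4-[(tert-butyldimethylsilyl)oxy]benzoic acid
Product: 21 3β-acetoxy-10β-[(tert-butyldimethylsilyl)oxy]-6α-{4-[(tert-butyldimethylsilyl)oxy]benzoyloxy}-5β-H-dauc-7-en-4β-ol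
Conditions: DCC, DMAP (1 equiv), CH2Cl2, rt → 40 °C
Reagents that add atoms: none
Why: Steglich esterification acylates the only free secondary alcohol (C6) with retention; the tertiary C4 hydroxyl does not react.

Step 13
Reactants: 21 3β-acetoxy-10β-[(tert-butyldimethylsilyl)oxy]-6α-{4-[(tert-butyldimethylsilyl)oxy]benzoyloxy}-5β-H-dauc-7-en-4β-ol
Product: 22 (1S,3S,4R,5R,6S,10S)-3β-acetoxy-4β,10β-dihydroxy-6α-(4-hydroxybenzoyloxy)-5β-H-dauc-7-ene (target)
Conditions: HF·pyridine, pyridine/THF, 0 °C → rt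
Reagents that add atoms: none
Why: Buffered fluoride desilylation removes the aryl and the C10 silyl ethers in one operation without touching the acetate or the aroyl ester.

## Compound list

1 | hydroxyacetone | CC(=O)CO | starting material
2 | ethyl 4-methyl-3-oxopentanoate | CCOC(=O)CC(=O)C(C)C | starting material
3 | 2-oxopropyl 4-methyl-3-oxopentanoate (acetonyl ester) | CC(=O)COC(=O)CC(=O)C(C)C | intermediate (not isolated)
4 | 4-methyl-3-(2-methylpropanoyl)furan-2(5H)-one | CC1=C(C(=O)C(C)C)C(=O)OC1 | intermediate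
5 | acetaldehyde | CC=O | starting material
6 | 2-[(3S)-3-methyl-4-(2-methylpropanoyl)-5-oxooxolan-3-yl]acetaldehyde (α-acyl carbon epimeric) | O=CC[C@]1(C)COC(=O)C1C(=O)C(C)C | intermediate
7 | (3aS,6aR)-3a-methyl-6-(propan-2-yl)-3,3a,4,6a-tetrahydro-1H-cyclopenta[c]furan-1-one (cis-fused) | C1=C(C(C)C)[C@H]2C(=O)OC[C@@]2(C)C1 | intermediate
8 | vinylmagnesium bromide | C=C[Mg]Br | starting material
9 | 1-ethenyl lactol (cyclic hemiketal) of 10, cis-fused | C=CC1(O)OC[C@@]2(C)CC=C(C(C)C)[C@@H]12 | intermediate (not isolated)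
10 | 1-[(1R,5S)-5-(hydroxymethyl)-5-methyl-2-(propan-2-yl)cyclopent-2-en-1-yl]prop-2-en-1-one | C=CC(=O)[C@@H]1C(C(C)C)=CC[C@]1(C)CO | intermediate
11 | (1S,2R)-1-methyl-2-(prop-2-enoyl)-3-(propan-2-yl)cyclopent-3-ene-1-carbaldehyde | C=CC(=O)[C@@H]1C(C(C)C)=CC[C@]1(C)C=O | intermediate
12 | 4,4,5,5-tetramethyl-2-(2-methylprop-2-en-1-yl)-1,3,2-dioxaborolane | CC(=C)CB1OC(C)(C)C(C)(C)O1 | starting material
13 | pinacol borate ester of 14 | C=CC(=O)[C@@H]1C(C(C)C)=CC[C@]1(C)[C@@H](OB2OC(C)(C)C(C)(C)O2)CC(C)=C | intermediate (not isolated)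
14 | 1-[(1R,5S)-5-[(1S)-1-hydroxy-3-methylbut-3-en-1-yl]-5-methyl-2-(propan-2-yl)cyclopent-2-en-1-yl]prop-2-en-1-one | C=CC(=O)[C@@H]1C(C(C)C)=CC[C@]1(C)[C@@H](O)CC(C)=C | intermediate
15 | (3aR,8S,8aS)-8-hydroxy-6,8a-dimethyl-3-(propan-2-yl)-3a,7,8,8a-tetrahydroazulen-4(1H)-one (10β-hydroxy-5β-H-dauca-3,7-dien-6-one) | C1(C(C)C)=CC[C@]2(C)[C@@H](O)CC(C)=CC(=O)[C@H]12 | intermediate
16 | (3aR,8S,8aS)-8-[(tert-butyldimethylsilyl)oxy]-6,8a-dimethyl-3-(propan-2-yl)-3a,7,8,8a-tetrahydroazulen-4(1H)-one | C1(C(C)C)=CC[C@]2(C)[C@@H](O[Si](C)(C)C(C)(C)C)CC(C)=CC(=O)[C@H]12 | intermediate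
17 | 10β-[(tert-butyldimethylsilyl)oxy]-3β,4β-dihydroxy-5β-H-dauc-7-en-6-one | O[C@H]1C[C@]2(C)[C@@H](O[Si](C)(C)C(C)(C)C)CC(C)=CC(=O)[C@@H]2[C@]1(O)C(C)C | intermediate
18 | 3β-acetoxy-10β-[(tert-butyldimethylsilyl)oxy]-4β-hydroxy-5β-H-dauc-7-en-6-one | CC(=O)O[C@H]1C[C@]2(C)[C@@H](O[Si](C)(C)C(C)(C)C)CC(C)=CC(=O)[C@@H]2[C@]1(O)C(C)C | intermediate
19 | 3β-acetoxy-10β-[(tert-butyldimethylsilyl)oxy]-5β-H-dauc-7-ene-4β,6α-diol | CC(=O)O[C@H]1C[C@]2(C)[C@@H](O[Si](C)(C)C(C)(C)C)CC(C)=C[C@H](O)[C@@H]2[C@]1(O)C(C)C | intermediate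
20 | 4-[(tert-butyldimethylsilyl)oxy]benzoic acid | CC(C)(C)[Si](C)(C)Oc1ccc(cc1)C(=O)O | starting material
21 | 3β-acetoxy-10β-[(tert-butyldimethylsilyl)oxy]-6α-{4-[(tert-butyldimethylsilyl)oxy]benzoyloxy}-5β-H-dauc-7-en-4β-ol | CC(=O)O[C@H]1C[C@]2(C)[C@@H](O[Si](C)(C)C(C)(C)C)CC(C)=C[C@H](OC(=O)c3ccc(O[Si](C)(C)C(C)(C)C)cc3)[C@@H]2[C@]1(O)C(C)C | intermediate
22 | (1S,3S,4R,5R,6S,10S)-3β-acetoxy-4β,10β-dihydroxy-6α-(4-hydroxybenzoyloxy)-5β-H-dauc-7-ene (CNP0146780.2) | CC(=O)O[C@H]1C[C@]2(C)[C@@H](O)CC(C)=C[C@H](OC(=O)c3ccc(O)cc3)[C@@H]2[C@]1(O)C(C)C | target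

## Step count and risks

Total steps: 13. Longest linear sequence: 13 (1/2 → 22).

Step 2 (the proposed new step) may fail through low reactivity of the tetrasubstituted acceptor, γ-deprotonation of 4 by the amine, or low enantioselectivity. The fallback uses known chemistry and sets out from 4. A Cu(OTf)2/t-Bu-bis(oxazoline)-catalysed enantioselective Hosomi–Sakurai conjugate allylation with allyltrimethylsilane (CH2Cl2, −78 °C), using whichever ligand enantiomer leads to the drawn configuration, gives (4S)-4-methyl-3-(2-methylpropanoyl)-4-(prop-2-en-1-yl)oxolan-2-one F1. Ozonolysis of its terminal alkene (O3, CH2Cl2, −78 °C; then PPh3) returns to the route at 6.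

Step 3 may fail because the β-keto lactone can chelate titanium, the lactone carbonyl can be reduced, or the open keto-aldehyde can sit as its cyclic enol-hemiacetal. The fallback sets out from 6 and separates C–C bond formation from deoxygenation. SmI2 (THF/t-BuOH, −78 °C) effects ketyl pinacol cyclisation to the cis-fused 5,6-cis-dihydroxy-3a-methyl-6-(propan-2-yl)hexahydro-1H-cyclopenta[c]furan-1-one F2. Thiocarbonyldiimidazole (DMAP, toluene, 90 °C) converts it into the cyclic thiocarbonate of that diol F3. Corey–Winter elimination (P(OMe)3, 110 °C) then returns to the route at 7.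

Step 4 may fail through double addition or conjugate addition to the liberated vinyl ketone, or through enolisation at C5. The fallback sets out from 7 and adds the vinyl group at the aldehyde oxidation level. DIBAL-H (CH2Cl2, −78 °C) gives the cis-fused lactol 3a-methyl-6-(propan-2-yl)-3,3a,4,6a-tetrahydro-1H-cyclopenta[c]furan-1-ol F4. Excess vinylmagnesium bromide (THF, 0 °C) opens it to the diol 1-[5-(hydroxymethyl)-5-methyl-2-(propan-2-yl)cyclopent-2-en-1-yl]prop-2-en-1-ol F5 (carbinol epimers, ring configuration as in 10). Double Dess–Martin oxidation of both hydroxyls then returns to the route at 11, bypassing 10.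

Further compounds
F1 | step 2 | (4S)-4-methyl-3-(2-methylpropanoyl)-4-(prop-2-en-1-yl)oxolan-2-one | C=CC[C@]1(C)COC(=O)C1C(=O)C(C)C
F2 | step 3 | cis-fused 5,6-cis-dihydroxy-3a-methyl-6-(propan-2-yl)hexahydro-1H-cyclopenta[c]furan-1-one | OC1C[C@]2(C)COC(=O)[C@@H]2C1(O)C(C)C
F3 | step 3 | cyclic thiocarbonate of F2 | S=C1OC2C[C@]3(C)COC(=O)[C@@H]3C2(O1)C(C)C
F4 | step 4 | cis-fused 3a-methyl-6-(propan-2-yl)-3,3a,4,6a-tetrahydro-1H-cyclopenta[c]furan-1-ol | OC1OC[C@@]2(C)CC=C(C(C)C)[C@@H]12
F5 | step 4 | 1-[5-(hydroxymethyl)-5-methyl-2-(propan-2-yl)cyclopent-2-en-1-yl]prop-2-en-1-ol | C=CC(O)[C@@H]1C(C(C)C)=CC[C@]1(C)CO
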